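Start from the leftover in the green flask, the E that has not become J. The flasks, their readings and the questions are these.

the same everywhere: E 0.38 M; D 0.38 M; G 0.19 mM

| charge | L | X | temperature | remark | time |
|---|---|---|---|---|---|
| green | 0.456 M | 0.038 M | 25 °C | the very flask that is asked about, followed so far |  |
| red | 0.91 M | 0.038 M | 31 °C | run made earlier |  |
| flask | 0.456 M | 0.0380 M | 25 °C |  | 15 min |

| run | time / min | J / % |
|---|---|---|
| green | 0.833 | 36.2 |
| green | 2.50 | 44.7 |
| green | 4.00 | 46.0 |
| green | 6.00 | 48.0 |
| green | 10.0 | 48.1 |
| green | 12.0 | 48.2 |
| green | 15.0 | 48.9 |
| red | 0.833 | 48.4 |
| red | 1.50 | 49.4 |
| red | 2.50 | 50.1 |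
| red | 3.00 | 50.1 |
| red | 4.00 | 49.8 |
| red | 5.00 | 49.5 |
| red | 6.00 | 49.3 |

(standard deviation of a reading: 0.5 percentage points)

- spring: at 15 min add L, 50.0 % of the amount charged, then wait 5.0 min
- dawn: change nothing and wait 5.0 min more
- dusk: at 15 min take out 90 % of the J then present, then wait 5.0 min
- midnight: at 15 min raise the temperature by 10 K, then wait 5.0 min
- noon: at 15 min add G, 50.0 % of the amount charged, then wait 5.0 min

- G is single-handed; E and D are mirror images of each other, charged as a racemate, each of them at the stated concentration
- removed J is counted in
- the numbers in the tables scatter by 0.5 percentage points (one standard deviation)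
- additions bring no volume worth counting

- J, in percent of the E and D together first charged, at 15 min
- which option adds most J ("none" when 2 percentage points or less is all one gets) (spring / dawn / dusk / midnight / noon / none)
- J present, with what was taken out counted in, in percent of the E and D together first charged, after spring
- J present, with what was taken out counted in, in percent of the E and D together first charged, after midnight

G is single-handed, so take E's share of the racemate, 50.0 %, as the ceiling of J. The red run, with twice the [L], reads 50.1 % at 2.50 min, which lies at that ceiling within the scatter of a reading. Now average the green readings from 10.0 min on, which gives 48.4 %, and commit to that for J at 15 min. The ceiling minus the J present is 1.6 percentage points; call this the room, the points of J that the E still unturned can give.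

Object first that a mean of noisy readings may sit high, which would make the room look smaller than it is. Its standard deviation is 0.29 points, smaller than the 0.4 points between room and margin, so the room probably stays under the margin.

Object next that the stall has no stated cause, and write the balance of L, the likely limiting reagent. Count one L for each J: of the 0.456 M charged, J then holds 0.368 M, which leaves 0.0882 M for anything else. That is more than the 0.0122 M the room asks for, so L sufficed unless D and X took it, and the balance leaves open whether they did or whether G has failed with L still unused.

Let that doubt stand, because the choice rests on another comparison: whichever option works, J has to come from E, and the room is smaller than the margin. So expect "none", with spring reaching the ceiling of 50.0 % and midnight staying near 48.4 % if L is what is short.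

The forecast gives 48.6 % for now, none for the best option, 49.6 % after spring and 48.9 % after midnight, on the ground that “Only about 1.5% of E remains”. It shares the choice of the reckoning above but differs in its numbers, since that reckoning gives 48.4 % for now and 50.0 % after spring.

The flask gives 48.8 % at 15 min and none for the best option, with spring adding 1.2 points to reach 50.0 %, and midnight ending at 48.9 %.

    L + X → Z (k = 0.0230 M⁻¹ s⁻¹, Ea = 57.0 kJ mol⁻¹)
    L + G + E → G + J (k = 570 M⁻² s⁻¹, Ea = 37.0 kJ mol⁻¹)
    L + G + D → G + Q (k = 27.0 M⁻² s⁻¹, Ea = 46.0 kJ mol⁻¹)
    (constants at 25 °C)

The room, 1.6 points from the readings, comes to 1.2 points from this J, and the green flask holds E 1.24 % at 15.0 min, with L at 0.79 % of its charge. Now take the neighbouring flask, the same recipe with [L] at 0.18 M. At 15.0 min it holds J 21.8 %, so its room is 28 points, larger than the margin, and E there stands at 28.2 %, with L at 0 % of its charge.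

The numbers in the tables are calculated with made-up constants; the scatter is artificial.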